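In the south-east run the target stays ahead of the isomer of the product until the two stand level at 41.6% and 41.8% of the charge. So I read it as substrate → target ⇌ isomer, with an even balance.

| flask | substrate | precatalyst | remark | time |
|---|---|---|---|---|
| south-east | 0.069 M | 6.9 µM | run made earlier |  |
| south | 0.069 M | 3.5 µM | run made earlier |  |
| east | 0.069 M | 5.2 µM | run made earlier |  |
| north-west | 0.035 M | 6.9 µM | run made earlier |  |
| winter | 0.069 M | 6.9 µM | a single well-mixed tank run continuously and read at steady state, 30 h in it on average |  |
| midnight | 0.069 M (fed, over 24.0 h) | 6.9 µM | a stirred flask in which substrate is dosed at a steady rate over 24.0 h without added volume, worked up at 30 h | 30 h |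
| dusk | 0.069 M | 6.9 µM | plug flow through a tube for 30 h, no back-mixing | 30 h |
| summer | 0.069 M | 6.9 µM | everything together in a closed stirred flask, run for 30 h | 30 h |

| run | time / h | target / % | isomer of the product / % |
|---|---|---|---|
| south-east | 6.00 | 11.5 | 7.1 |
| south-east | 12.0 | 29.4 | 23.8 |
| south-east | 20.0 | 39.0 | 33.5 |
| south-east | 25.0 | 41.1 | 38.3 |
| south-east | 30.0 | 41.6 | 41.8 |
| south | 3.00 | 0 | 0 |
| south | 10.0 | 13.4 | 7.6 |
| south | 15.0 | 25.2 | 17.7 |
| south | 25.0 | 35.2 | 33.9 |
| south | 40.0 | 40.7 | 39.7 |
| east | 3.00 | 4.6 | 1.1 |
| east | 10.0 | 20.5 | 12.5 |
| east | 15.0 | 28.7 | 24.2 |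
| east | 25.0 | 38.6 | 37.0 |
| east | 40.0 | 43.1 | 43.0 |
| north-west | 8.00 | 12.7 | 5.2 |
| north-west | 15.0 | 26.2 | 21.1 |
| north-west | 20.0 | 32.1 | 27.3 |
| north-west | 30.0 | 37.5 | 35.2 |
| north-west | 40.0 | 39.1 | 39.4 |

(readings scatter by 1 percentage point)

- the stated concentrations are those of everything mixed, before any reaction; amounts are the same in each set-up
- the feed brings no volume worth counting
- the earlier runs were made in a closed, stirred flask

* the set-up with the highest share of target in all that became target or isomer of the product, at the outlet or at the end ("none" if the first two lie within 2 percentage points) (winter / midnight / dusk / summer / none)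
* share of target in all that became target or isomer of the product, at the outlet or at the end, winter
* share of target in all that became target or isomer of the product, at the outlet or at the end, midnight
* share of target in all that became target or isomer of the product, at the outlet or at the end, dusk
* share of target in all that became target or isomer of the product, at the outlet or at the end, summer

Two times matter to me. Call the lead c(target) − c(isomer). The isomer grows at lead/(2τ), so in the south-east run τ is the area under the lead over time, divided by twice the last isomer reading:

τ = 1.15 h / (2 × 41.8%) = 1.37 h

This evening-out time (the relaxation time) is a reading. The other time is the fill time T: what has been made, divided by the present rate of making. While τ is much shorter than T, the lead equals that rate times τ, so: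

share = 0.5 × (1 + τ/T)

Summer is the south-east recipe, and the last interval of the south-east run reads T = 104 h, a rough reading but much longer than τ, so I reckon 50.7% for summer and for dusk, whose tube ages its liquid the same way. In winter's tank the outflow also carries lead away, and T becomes the mean stay plus τ:

share = 52.2%

For midnight I have no reading to set T by.

The forecast gives winter 53.2%, midnight 53%, dusk 50.5%, summer 50.5% and best none, on the ground that “Target share follows conversion rather than time or concentration”. My winter figure is lower than the forecast's.

The flask gives winter 52.3%, midnight 51.9%, dusk 50.6%, summer 50.6% and best none. Removing the brake by c(substrate) in the rate law of the turning of substrate into target leaves winter's share as it is.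

    substrate + enzyme → target + enzyme, rate k1*[substrate]^2.5*[enzyme]/(1 + ([substrate]/Kh1)^2.5) (0.0530 M, k = 2200 M⁻²·⁵ s⁻¹)
    target ⇌ isomer of the product (K = 1.00, k = 9.50 × 10⁻⁵ s⁻¹)
    precatalyst → enzyme (k = 9.80 × 10⁻⁶ s⁻¹)

Read backward through the rule, summer's share gives T = 106 h and midnight's gives 35.2 h, which is shorter, and midnight ends with 23.1% of its charge still substrate. Dusk, with summer's share, ends with 16.0% still substrate. Summer's share has not quite come to rest at 30 h: left until 300 h, it is 50.0%, a change of 0.60 percentage points.

(The numbers in the tables are calculated for an exercise; noise was put on by code.)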